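**Plan**
- Retrosynthesis: remove five benzyl ethers and a bromine cap on C8 of ring D, then cut both aryl bonds of C4, namely C4–C6 (ring D, interflavan bond) and C4–C4a (ring C of the upper flavan). This leads back to an open-chain (S)-3-aryloxy-3-arylpropanal and 8-bromo-tri-O-benzyl-epiafzelechin; the aldehyde is traced to an aryl homoallyl ether and 4-(benzyloxy)benzaldehyde.
- Forward: allylboration sets C2, copper-catalysed O-arylation attaches ring A to O1, oxidative cleavage turns the allyl end into the C4 aldehyde. Ring C is closed last by C4–C4a bond formation, and the cation that results is captured in the same flask by C6 of ring D.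
- Enabling feature: in ring A, C4a lies ortho to O1 and para to O7, so it is the most nucleophilic ring carbon, and once it is bonded to C4 that carbon is a 2,4-dioxygenated benzylic centre that ionises easily. Ring D is a phloroglucinol ether with C8 capped by bromine, so only C6 can attack.
- Stereochemistry: C2 (S) comes from reagent-controlled allylboration and is carried on with retention. C4 (R, trans to the 2-aryl group) comes from quasi-axial capture of the cyclic cation. C2 and C3 of the lower unit come from (−)-epiafzelechin.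

Key step: step 6

Assumption: (−)-epiafzelechin (2R,3R) is bought as the natural product, and hindered rotation about the C4–C6 bond in 13 and 14 is treated as conformational, not as a stereochemical element.

**Step 1**
Reactants: 1 4-(benzyloxy)benzaldehyde
Product: 3 (S)-1-[4-(benzyloxy)phenyl]but-3-en-1-ol, via borinate ester 2 (not isolated)
Conditions: (−)-Ipc2BOMe (from (+)-α-pinene), allylmagnesium bromide, Et2O, 0 °C to rt; then 1, −78 °C; then NaOH, H2O2, rt
Reagents that add atoms: allylmagnesium bromide, C=CC[Mg]Br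
Why: Brown allylboration through a chair-like Zimmerman–Traxler transition state, in which the isopinocampheyl groups of the (+)-α-pinene series direct allyl transfer to the Si face of the aryl aldehyde and so set the (S) carbinol centre that becomes C2 of the upper flavan.

**Step 2**
Reactants: 3 (S)-1-[4-(benzyloxy)phenyl]but-3-en-1-ol (1.0 equiv), 4 1-(benzyloxy)-3-iodobenzene (1.5 equiv)
Product: 5 1-(benzyloxy)-3-{[(1S)-1-[4-(benzyloxy)phenyl]but-3-en-1-yl]oxy}benzene
Conditions: CuI (10 mol%), 3,4,7,8-tetramethyl-1,10-phenanthroline (20 mol%), Cs2CO3, toluene, 110 °C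
Reagents that add atoms: none
Why: Ullmann-type copper-catalysed C–O coupling forms the aryl–oxygen bond and leaves the C–O bond of the stereocentre untouched, so the (S) configuration should be carried over unchanged at this easily ionised 4-alkoxybenzylic carbon.

**Step 3**
Reactants: 5 1-(benzyloxy)-3-{[(1S)-1-[4-(benzyloxy)phenyl]but-3-en-1-yl]oxy}benzene
Product: 7 (3S)-3-[3-(benzyloxy)phenoxy]-3-[4-(benzyloxy)phenyl]propanal, via 1,2-diol 6 (not isolated)
Conditions: OsO4 (2 mol%), NaIO4, 2,6-lutidine, dioxane/H2O 3:1, rt; crude aldehyde used without delay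
Reagents that add atoms: OsO4, O=[Os](=O)(=O)=O (delivers the aldehyde oxygen; regenerated by NaIO4, [Na+].[O-]I(=O)(=O)=O)
Why: Lemieux–Johnson oxidative cleavage (catalytic dihydroxylation, then periodate glycol cleavage, buffered by 2,6-lutidine) removes the terminal carbon and leaves the C2–C3–C4 chain as an aldehyde, while the electron-rich arenes, the benzyl ethers and the stereocentre are not touched.

**Step 4**
Reactants: 8 (−)-epiafzelechin
Product: 9 (2R,3R)-5,7-bis(benzyloxy)-2-[4-(benzyloxy)phenyl]chroman-3-ol
Conditions: BnBr (3.3 equiv), K2CO3, DMF, 0 °C to rt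
Reagents that add atoms: benzyl bromide, BrCc1ccccc1
Why: Williamson etherification under weak-base conditions benzylates the three phenols only, since K2CO3 does not deprotonate the secondary alcohol at C3, and the stereocentres are not involved.

**Step 5**
Reactants: 9 (2R,3R)-5,7-bis(benzyloxy)-2-[4-(benzyloxy)phenyl]chroman-3-ol
Product: 10 (2R,3R)-5,7-bis(benzyloxy)-2-[4-(benzyloxy)phenyl]-8-bromochroman-3-ol
Conditions: NBS (1.0 equiv), CH2Cl2, −78 °C to rt
Reagents that add atoms: N-bromosuccinimide, O=C1CCC(=O)N1Br
Why: Electrophilic aromatic bromination of the phloroglucinol-type ring D, for which O-benzylated flavan-3-ols are known to react at C8 in preference to C6, installs a removable cap so that C6 is the only nucleophilic carbon left.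

**Step 6**
Reactants: 7 (3S)-3-[3-(benzyloxy)phenoxy]-3-[4-(benzyloxy)phenyl]propanal, 10 (2R,3R)-5,7-bis(benzyloxy)-2-[4-(benzyloxy)phenyl]-8-bromochroman-3-ol
Product: 13 (2R,3R)-5,7-bis(benzyloxy)-6-{(2S,4R)-7-(benzyloxy)-2-[4-(benzyloxy)phenyl]chroman-4-yl}-2-[4-(benzyloxy)phenyl]-8-bromochroman-3-ol, via flavan-4-ol 11 (not isolated), via flavan-4-yl cation 12 (not isolated)
Conditions: 7, TMSOTf (0.3 equiv), 4 Å MS, CH2Cl2, −78 °C; then 10 (1.5 equiv, excess recovered), −78 to −30 °C
Reagents that add atoms: none
Why: TMSOTf turns the aldehyde into a silyloxycarbenium ion that ring A attacks through C4a, the carbon ortho to O1 and para to the 7-benzyloxy group, so that the C4–C4a bond closes ring C as chroman-4-ol 11 (6-exo-trig electrophilic aromatic substitution, an intramolecular Friedel–Crafts hydroxyalkylation); the acid then ionises 11 to the 2,4-dioxygenated benzylic cation 12, which C6 of 10 captures. The closest known reaction types are the carbonyl–arene cyclisation of aryl-tethered aldehydes with capture of the resulting benzylic cation by a second arene, and the Friedel–Crafts coupling of flavan-4-ols or 4-alkoxyflavans with phloroglucinol-type nucleophiles. The carbinol centre of 11 is erased on ionisation, and C4 of 13 is set under control of C2: in the sofa-shaped cation the 2-aryl group lies pseudo-equatorial and the nucleophile should enter quasi-axially on the face anti to it, which gives the 2,4-trans (2S,4R) arrangement. Ring closure needs regioselectivity for the position para to the benzyloxy group over the position between the two oxygens (secured by sterics) and must outrun loss of the aryloxy group (secured by the low temperature and the six-membered intramolecular pathway, with 10 added only afterwards). On ring D only C6 can react because C8 carries the bromine cap, and any minor enantiomer of 7 would end up as a diastereomer of 13 that chromatography can remove.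

**Step 7**
Reactants: 13 (2R,3R)-5,7-bis(benzyloxy)-6-{(2S,4R)-7-(benzyloxy)-2-[4-(benzyloxy)phenyl]chroman-4-yl}-2-[4-(benzyloxy)phenyl]-8-bromochroman-3-ol
Product: 14 (2R,3R)-6-[(2S,4R)-7-hydroxy-2-(4-hydroxyphenyl)chroman-4-yl]-2-(4-hydroxyphenyl)chroman-3,5,7-triol
Conditions: H2 (1 atm), Pd(OH)2/C, NaOAc, THF/MeOH/H2O, rt
Reagents that add atoms: none
Why: Catalytic hydrogenolysis should cleave the five benzyl ethers and the aryl C–Br bond in one operation, with NaOAc taking up the HBr so that the acid-labile interflavan bond is not exposed to acid; the cyclic benzylic C2–O1 ethers of flavans are known to survive these conditions.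

**Compound list**
1 | 4-(benzyloxy)benzaldehyde | O=Cc1ccc(OCc2ccccc2)cc1 | starting material
2 | (S)-1-[4-(benzyloxy)phenyl]but-3-en-1-yl diisopinocampheylborinate, (+)-α-pinene series (not isolated) | C=CC[C@H](OB([C@H]1[C@H](C)[C@H]2C[C@@H](C1)C2(C)C)[C@H]1[C@H](C)[C@H]2C[C@@H](C1)C2(C)C)c1ccc(OCc2ccccc2)cc1 | intermediate
3 | (S)-1-[4-(benzyloxy)phenyl]but-3-en-1-ol | C=CC[C@H](O)c1ccc(OCc2ccccc2)cc1 | intermediate
4 | 1-(benzyloxy)-3-iodobenzene | Ic1cccc(OCc2ccccc2)c1 | starting material
5 | 1-(benzyloxy)-3-{[(1S)-1-[4-(benzyloxy)phenyl]but-3-en-1-yl]oxy}benzene | C=CC[C@H](Oc1cccc(OCc2ccccc2)c1)c1ccc(OCc2ccccc2)cc1 | intermediate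
6 | (4S)-4-[3-(benzyloxy)phenoxy]-4-[4-(benzyloxy)phenyl]butane-1,2-diol, both epimers at the new carbinol carbon (not isolated) | OCC(O)C[C@H](Oc1cccc(OCc2ccccc2)c1)c1ccc(OCc2ccccc2)cc1 | intermediate
7 | (3S)-3-[3-(benzyloxy)phenoxy]-3-[4-(benzyloxy)phenyl]propanal | O=CC[C@H](Oc1cccc(OCc2ccccc2)c1)c1ccc(OCc2ccccc2)cc1 | intermediate
8 | (−)-epiafzelechin, (2R,3R)-2-(4-hydroxyphenyl)chroman-3,5,7-triol | O[C@@H]1Cc2c(O)cc(O)cc2O[C@@H]1c1ccc(O)cc1 | starting material
9 | (2R,3R)-5,7-bis(benzyloxy)-2-[4-(benzyloxy)phenyl]chroman-3-ol | O[C@@H]1Cc2c(OCc3ccccc3)cc(OCc3ccccc3)cc2O[C@@H]1c1ccc(OCc2ccccc2)cc1 | intermediate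
10 | (2R,3R)-5,7-bis(benzyloxy)-2-[4-(benzyloxy)phenyl]-8-bromochroman-3-ol | O[C@@H]1Cc2c(OCc3ccccc3)cc(OCc3ccccc3)c(Br)c2O[C@@H]1c1ccc(OCc2ccccc2)cc1 | intermediate
11 | (2S)-7-(benzyloxy)-2-[4-(benzyloxy)phenyl]chroman-4-ol, both C4 epimers (not isolated) | OC1C[C@@H](c2ccc(OCc3ccccc3)cc2)Oc2cc(OCc3ccccc3)ccc21 | intermediate
12 | (2S)-7-(benzyloxy)-2-[4-(benzyloxy)phenyl]chroman-4-ylium, ion pair with the catalyst anion (not isolated) | [CH+]1C[C@@H](c2ccc(OCc3ccccc3)cc2)Oc2cc(OCc3ccccc3)ccc21 | intermediate
13 | (2R,3R)-5,7-bis(benzyloxy)-6-{(2S,4R)-7-(benzyloxy)-2-[4-(benzyloxy)phenyl]chroman-4-yl}-2-[4-(benzyloxy)phenyl]-8-bromochroman-3-ol | C(c5ccccc5)Oc1ccc([C@@H]2C[C@@H](c3c(OCc5ccccc5)c(Br)c4c(c3OCc5ccccc5)C[C@@H](O)[C@@H](c3ccc(OCc5ccccc5)cc3)O4)c3ccc(OCc5ccccc5)cc3O2)cc1 | intermediate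
14 | (2R,3R)-6-[(2S,4R)-7-hydroxy-2-(4-hydroxyphenyl)chroman-4-yl]-2-(4-hydroxyphenyl)chroman-3,5,7-triol | Oc1ccc([C@@H]2C[C@@H](c3c(O)cc4c(c3O)C[C@@H](O)[C@@H](c3ccc(O)cc3)O4)c3ccc(O)cc3O2)cc1 | target

**Step count and risks**
Total step count: 7. Longest linear sequence: 5 steps (steps 1, 2, 3, 6, 7).

Steps most likely to fail:

1. Step 6. The cation 12 is formed before the nucleophile is present and may lose a proton and oligomerise, and the acid may ionise the benzylic C2–O1 ether, before the hindered C6 position captures the cation. The fallback sets out from 7. Aldehyde 7 is treated with phenylmethanethiol and catalytic TMSOTf in CH2Cl2 at −78 °C, so that the cation from ring closure is trapped at once by sulfur as (2S)-4-(benzylsulfanyl)-7-(benzyloxy)-2-[4-(benzyloxy)phenyl]chroman F1, a C4-epimer mixture that should be stable to chromatography. F1 and 10 are then joined with AgBF4 in THF at 0 °C, a thiophilic activation under near-neutral conditions with the nucleophile present from the start, which comes back to the route at 13.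

2. Step 2. The copper alkoxide of the secondary benzylic alcohol may be oxidised to the ketone, or the hindered C–O coupling may be slow enough for base-induced decomposition at 110 °C to take over. The fallback sets out from 1. Allylboration with the enantiomeric reagent made from (+)-Ipc2BOMe (the (−)-α-pinene series) gives, through the (R)-configured diisopinocampheylborinate F2, (R)-1-[4-(benzyloxy)phenyl]but-3-en-1-ol F3. A Mitsunobu reaction of F3 with 3-(benzyloxy)phenol (PPh3, DIAD, toluene, −20 °C) then forms the aryl ether with inversion at carbon and comes back to the route at 5.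

3. Step 3. The aryloxide may be lost from the aldehyde by β-elimination (retro-oxa-Michael) under the buffered aqueous conditions or during purification. The fallback sets out from 5. Ozonolysis in CH2Cl2/MeOH at −78 °C, reduction with Me2S and, in the same flask, HC(OMe)3 with PPTS convert the alkene into (3S)-1-(benzyloxy)-3-{1-[4-(benzyloxy)phenyl]-3,3-dimethoxypropoxy}benzene F4, an acetal that cannot eliminate by enolisation. F4 takes the place of 7 in step 6: TMSOTf forms an oxocarbenium ion that closes ring C to (2S)-7-(benzyloxy)-2-[4-(benzyloxy)phenyl]-4-methoxychroman F5 (not isolated), which is ionised on to cation 12 and captured by 10, so the fallback comes back to the route at 13.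

**Further compounds**
F1 | step 6 | (2S)-4-(benzylsulfanyl)-7-(benzyloxy)-2-[4-(benzyloxy)phenyl]chroman, both C4 epimers | C(c1ccccc1)SC1C[C@@H](c2ccc(OCc3ccccc3)cc2)Oc2cc(OCc3ccccc3)ccc21
F2 | step 2 | (R)-1-[4-(benzyloxy)phenyl]but-3-en-1-yl diisopinocampheylborinate, (−)-α-pinene series (not isolated) | C=CC[C@@H](OB([C@@H]1[C@@H](C)[C@@H]2C[C@H](C1)C2(C)C)[C@@H]1[C@@H](C)[C@@H]2C[C@H](C1)C2(C)C)c1ccc(OCc2ccccc2)cc1
F3 | step 2 | (R)-1-[4-(benzyloxy)phenyl]but-3-en-1-ol | C=CC[C@@H](O)c1ccc(OCc2ccccc2)cc1
F4 | step 3 | (3S)-1-(benzyloxy)-3-{1-[4-(benzyloxy)phenyl]-3,3-dimethoxypropoxy}benzene | COC(OC)C[C@H](Oc1cccc(OCc2ccccc2)c1)c1ccc(OCc2ccccc2)cc1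
F5 | step 3 | (2S)-7-(benzyloxy)-2-[4-(benzyloxy)phenyl]-4-methoxychroman, both C4 epimers (not isolated) | COC1C[C@@H](c2ccc(OCc3ccccc3)cc2)Oc2cc(OCc3ccccc3)ccc21
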